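**Assumption:** 3-ethoxy-2-methylcyclohex-2-en-1-one (9) is treated as purchasable (otherwise one step from 2-methylcyclohexane-1,3-dione, EtOH, TsOH); the catalyst antipodes in steps 3 and 6 are those that give the configurations drawn.

## Retrosynthetic overview

1. The 1,2-dioxane is closed last: a C6 tertiary peroxide anion opens a trans-β-lactone at its alkyl C–O carbon (6-exo-tet SN2), setting C3 by inversion; C2 is already in the lactone.
2. The β-lactone comes from a catalytic asymmetric ketene–aldehyde [2+2]; the cyclohexenone (masked as a 3-ethoxy-dienyl triflate) is attached at C8 by sp3–sp2 Negishi coupling.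
3. The C3-aldehyde/C8-iodide chain comes from an ε-lactone made by enantioselective Baeyer–Villiger desymmetrization of mirror-symmetric 4-methyl-4-(silylperoxy)cyclohexanone, which sets C6 (key step).
4. That ketone comes from Mukaiyama–Isayama peroxidation of 4-methylcyclohex-3-enone, made by Birch reduction of 4-methylanisole; the arene supplies C3–C8 and the C6 methyl.
5. Ring order: carbocycle pre-formed from 9; oxepanone (temporary), then oxetanone (temporary), then the 1,2-dioxane.

## Route

**Step 1**
Reactants: 1, 4-methylanisole
Product: 2, 4-methylcyclohex-3-en-1-one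
Conditions: Li, NH3(l), t-BuOH, THF, −78 → −33 °C; then (CO2H)2, H2O/MeOH, rt (dihydroanisole not isolated)
Reagents that add atoms: water, O (becomes the carbonyl oxygen; OMe leaves as MeOH)
Why: Birch reduction gives 1-methoxy-4-methylcyclohexa-1,4-diene (OMe and Me stay on the surviving alkenes), and mild oxalic-acid hydrolysis of the enol ether gives the β,γ-unsaturated ketone without conjugation; no stereocentre.

**Step 2**
Reactants: 2, 4-methylcyclohex-3-en-1-one
Product: 3, 4-methyl-4-[(triethylsilyl)peroxy]cyclohexan-1-one (achiral, mirror plane through C1/C4)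
Conditions: Co(thd)2 (5 mol%), O2 (1 atm), Et3SiH, ClCH2CH2Cl, rt
Reagents that add atoms: dioxygen, O=O; triethylsilane, CC[SiH](CC)CC
Why: Mukaiyama–Isayama hydroperoxysilylation: Co–H hydrogen-atom transfer to the trisubstituted alkene gives the tertiary radical, which traps O2 and is silylated to the Markovnikov tertiary silyl peroxide, leaving the ketone untouched.

**Step 3 (key step)**
Reactants: 3, 4-methyl-4-[(triethylsilyl)peroxy]cyclohexan-1-one
Product: 4, (5S)-5-methyl-5-[(triethylsilyl)peroxy]oxepan-2-one
Conditions: Sc(OTf)3 (5 mol%), chiral N,N′-dioxide ligand (6 mol%), m-CPBA (1.2 equiv), EtOAc, −20 °C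
Reagents that add atoms: m-CPBA, O=C(OO)c1cccc(Cl)c1
Why: Catalytic asymmetric Baeyer–Villiger desymmetrization: the chiral Sc(III) complex lets only one of the two enantiotopic α-CH2 groups migrate in the Criegee intermediate, which makes the peroxide carbon the C6 stereocentre (5S here = 6R in the target, CIP priority switch) and differentiates the arms as acyl (→C3) and alkoxy (→C8); any minor enantiomer becomes a separable diastereomer after step 6.

**Step 4**
Reactants: 4, (5S)-5-methyl-5-[(triethylsilyl)peroxy]oxepan-2-one
Product: 5, (4S)-6-hydroxy-4-methyl-4-[(triethylsilyl)peroxy]hexanal (in equilibrium with a minor 7-membered lactol)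
Conditions: DIBAL-H (1.05 equiv), CH2Cl2, −78 °C; Rochelle salt
Reagents that add atoms: none
Why: Partial lactone reduction stops at the tetrahedral aluminate at −78 °C, a temperature at which hindered peroxides survive DIBAL, and the ε-hydroxy aldehyde is mainly open-chain; C6 is untouched.

**Step 5**
Reactants: 5, (4S)-6-hydroxy-4-methyl-4-[(triethylsilyl)peroxy]hexanal
Product: 6, (4S)-6-iodo-4-methyl-4-[(triethylsilyl)peroxy]hexanal
Conditions: PPh3, I2, imidazole (premixed), CH2Cl2, 0 °C
Reagents that add atoms: iodine, II
Why: Appel iodination of the primary alcohol of the open-chain tautomer via the alkoxyphosphonium salt (premixing leaves no free phosphine to reduce the peroxide); the aldehyde and C6 are unaffected.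

**Step 6**
Reactants: 6, (4S)-6-iodo-4-methyl-4-[(triethylsilyl)peroxy]hexanal; 7, propionyl bromide
Product: 8, (3R,4R)-4-{(3S)-5-iodo-3-methyl-3-[(triethylsilyl)peroxy]pentyl}-3-methyloxetan-2-one
Conditions: 7, i-Pr2NEt, chiral Al(III)–salen bis(pyridinium) catalyst (10 mol%), CH2Cl2, −70 °C
Reagents that add atoms: propionyl bromide (7), CCC(=O)Br
Why: Trans-selective catalytic asymmetric ketene–aldehyde [2+2] cyclocondensation (methylketene generated in situ) sets C2 (R) and the C3 carbinol carbon (R, to be inverted) under catalyst control, independent of remote C6, and the alkyl iodide and silyl peroxide are inert at −70 °C.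

**Step 7**
Reactants: 9, 3-ethoxy-2-methylcyclohex-2-en-1-one; 10, iodomethane
Product: 11, 3-ethoxy-2,6,6-trimethylcyclohex-2-en-1-one
Conditions: LDA, THF, −78 °C, then MeI, → 0 °C; repeat LDA/MeI in the same flask
Reagents that add atoms: iodomethane (10), CI
Why: Stork–Danheiser kinetic α′-deprotonation/alkylation of the vinylogous ester, run twice, installs the gem-dimethyl group; no stereocentre.

**Step 8**
Reactants: 11, 3-ethoxy-2,6,6-trimethylcyclohex-2-en-1-one
Product: 12, 3-ethoxy-2,6,6-trimethylcyclohexa-1,3-dien-1-yl trifluoromethanesulfonate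
Conditions: LDA, THF, −78 °C; PhNTf2, → 0 °C
Reagents that add atoms: N-phenyl-bis(trifluoromethanesulfonimide), O=S(=O)(N(c1ccccc1)S(=O)(=O)C(F)(F)F)C(F)(F)F
Why: With α′ blocked, LDA removes the γ-hydrogen and O-triflation of the extended enolate gives a regiodefined dienyl triflate, i.e. a masked 3-oxocyclohexenyl electrophile with the leaving group on the carbon flanked by CMe2 and C–Me.

**Step 9**
Reactants: 8, (3R,4R)-4-{(3S)-5-iodo-3-methyl-3-[(triethylsilyl)peroxy]pentyl}-3-methyloxetan-2-one; 12, the dienyl triflate
Product: 13, (3R,4R)-4-{(3R)-5-(3-ethoxy-2,6,6-trimethylcyclohexa-1,3-dien-1-yl)-3-methyl-3-[(triethylsilyl)peroxy]pentyl}-3-methyloxetan-2-one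
Conditions: Zn dust (TMSCl/BrCH2CH2Br-activated), LiCl, THF, 25 °C; then 12, Pd(OAc)2 (2 mol%), SPhos (4 mol%), 25 °C; pH 7 work-up
Reagents that add atoms: dienyl triflate 12 (reactant), CCOC1=CCC(C)(C)C(OS(=O)(=O)C(F)(F)F)=C1C
Why: Negishi sp3–sp2 coupling: zinc inserts into the primary C–I bond and Pd couples the alkylzinc with the hindered vinyl triflate under neutral conditions that the β-lactone, the hindered silyl peroxide and the enol ether are expected to survive (this tolerance is untested); no stereocentre is touched (the C6 descriptor changes from S to R only through CIP priorities).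

**Step 10**
Reactants: 13, the coupled β-lactone; 10, iodomethane
Product: 14, methyl (2R)-2-{(3S,6R)-6-methyl-6-[2-(2,6,6-trimethyl-3-oxocyclohex-1-en-1-yl)ethyl]-1,2-dioxan-3-yl}propanoate (methyl diacarnoate A)
Conditions: TBAF (1.05 equiv), THF (5 mM), −20 → 0 °C; then MeI, DMF, rt; then 1 M HCl, THF, 0 °C
Reagents that add atoms: iodomethane (10), CI; water, O (enone oxygen; OEt leaves as EtOH)
Why: Proposed new method: fluoride unmasks the tertiary peroxide anion, which attacks the lactone alkyl C–O carbon in a 6-exo-tet SN2 (inversion; acyl attack would need an 8-membered ring), closing the 1,2-dioxane and setting C3 (S), after which the carboxylate is methylated and dilute acid hydrolyses the dienol ether to the enone; the closest known chemistry is SN2 opening of β-lactones by azide, thiolate or carboxylate with inversion and 6-exo-tet alkylation of hydroperoxides by sulfonates.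

## Compound list

1 | 4-methylanisole | COc1ccc(C)cc1 | starting material
2 | 4-methylcyclohex-3-en-1-one | CC1=CCC(=O)CC1 | intermediate
3 | 4-methyl-4-[(triethylsilyl)peroxy]cyclohexan-1-one | CC[Si](CC)(CC)OOC1(C)CCC(=O)CC1 | intermediate
4 | (5S)-5-methyl-5-[(triethylsilyl)peroxy]oxepan-2-one | O=C1CC[C@](C)(OO[Si](CC)(CC)CC)CCO1 | intermediate
5 | (4S)-6-hydroxy-4-methyl-4-[(triethylsilyl)peroxy]hexanal | O=CCC[C@@](C)(CCO)OO[Si](CC)(CC)CC | intermediate
6 | (4S)-6-iodo-4-methyl-4-[(triethylsilyl)peroxy]hexanal | O=CCC[C@@](C)(CCI)OO[Si](CC)(CC)CC | intermediate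
7 | propionyl bromide | CCC(=O)Br | starting material
8 | (3R,4R)-4-{(3S)-5-iodo-3-methyl-3-[(triethylsilyl)peroxy]pentyl}-3-methyloxetan-2-one | O=C1[C@H](C)[C@@H](CC[C@@](C)(CCI)OO[Si](CC)(CC)CC)O1 | intermediate
9 | 3-ethoxy-2-methylcyclohex-2-en-1-one | CCOC1=C(C)C(=O)CCC1 | starting material
10 | iodomethane | CI | starting material
11 | 3-ethoxy-2,6,6-trimethylcyclohex-2-en-1-one | CCOC1=C(C)C(=O)C(C)(C)CC1 | intermediate
12 | 3-ethoxy-2,6,6-trimethylcyclohexa-1,3-dien-1-yl trifluoromethanesulfonate | CCOC1=CCC(C)(C)C(OS(=O)(=O)C(F)(F)F)=C1C | intermediate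
13 | (3R,4R)-4-{(3R)-5-(3-ethoxy-2,6,6-trimethylcyclohexa-1,3-dien-1-yl)-3-methyl-3-[(triethylsilyl)peroxy]pentyl}-3-methyloxetan-2-one | O=C1[C@H](C)[C@@H](CC[C@@](C)(CCC2=C(C)C(OCC)=CCC2(C)C)OO[Si](CC)(CC)CC)O1 | intermediate
14 | methyl (2R)-2-{(3S,6R)-6-methyl-6-[2-(2,6,6-trimethyl-3-oxocyclohex-1-en-1-yl)ethyl]-1,2-dioxan-3-yl}propanoate | COC(=O)[C@H](C)[C@@H]1CC[C@@](C)(CCC2=C(C)C(=O)CCC2(C)C)OO1 | target

## Step count and risks

Total steps: 10. Longest linear sequence: 8 (steps 1–6, 9, 10); steps 7–8 are a two-step side branch.

Three steps most likely to fail: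

1. **Step 3.** The enantioselectivity may be modest because CH3 and OOSiEt3 give only a small conformational bias, and the Lewis acid may degrade the silyl peroxide. Fallback: run the Baeyer–Villiger with plain m-CPBA (racemic 4) and use step 6 as a resolution, since the catalyst-controlled β-lactone formation turns the two C6 enantiomers into chromatographically separable diastereomers of 8.
2. **Step 9.** Zn(0) or Pd(0) may reduce the O–O bond or open the β-lactone. Fallback: make the C8–ring bond before any peroxide exists. Ozonolyse the enol-ether alkene of the Birch diene of 1 (NaBH4 work-up) to methyl (Z)-6-hydroxy-4-methylhex-3-enoate, then Appel, Negishi with 12, Mukaiyama–Isayama peroxidation of the trisubstituted alkene and ester-to-aldehyde reduction, and continue with steps 6 and 10, separating the C6 epimers as diastereomers.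
3. **Step 10.** The peroxide anion may not open the β-lactone cleanly (oligomerization or acyl attack). Fallback: drop the β-lactone and convert the C3 aldehyde into the (E)-2-methyl-enoate (Ph3P=C(CH3)CO2Me). After coupling and desilylation, close the dioxane by amine-promoted intramolecular oxa-Michael addition of the hydroperoxide (Et2NH, CF3CH2OH), and separate the C2/C3 diastereomers.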